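The readings were generated by integration with made-up constants.

The easy step is a subtraction: we take the J left, charge minus cX, and work with that instead of the X made. Cedar carries more J than any of the earlier runs.

| setting | birch | alder | elm | ash | cedar |
|---|---|---|---|---|---|
| J | 250 mM | 150 mM | 380 mM | 250 mM | 610 mM |
| Z | 25.0 mM | 25.0 mM | 25.0 mM | 50.0 mM | 25.0 mM |
| time |  |  |  |  | 90 min |

| birch run: time / min | birch run: [X] / mM | alder run: time / min | alder run: [X] / mM | elm run: time / min | elm run: [X] / mM | ash run: time / min | ash run: [X] / mM |
|---|---|---|---|---|---|---|---|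
| 4.0 | 2.4 | 4.0 | 2.4 | 4.0 | 2.8 | 4.0 | 3.9 |
| 12 | 20.7 | 12 | 12.4 | 12 | 25.9 | 12 | 38.2 |
| 23 | 51.2 | 23 | 35.0 | 23 | 64.8 | 23 | 89.9 |
| 37 | 80.7 | 37 | 56.8 | 37 | 105.2 | 37 | 127.9 |
| 53 | 101.8 | 53 | 71.4 | 53 | 134.0 | 53 | 149.0 |
| 70 | 114.2 | 70 | 78.5 | 70 | 146.8 | 70 | 153.2 |
| 90 | 117.8 | 90 | 84.3 | 90 | 153.6 | 90 | 157.0 |

(readings scatter by 0.8 mM)

- apparent order in [Z] of the starting rate, round the charge of the birch run (the rate where two percent of its J have turned into X)
- apparent order in [J] of the starting rate, round the charge of the birch run (the rate where two percent of its J have turned into X) (one fixed amount of X, the same in the runs compared)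
- X in the cedar run at 90 min, as a share of the J charged

- Overall: J -> X, with Z as catalyst.
- Constant volume, constant temperature.
- What is held in complexes is read along with the free species.
- An order is taken over about fifteen percent of the charge, up and down.

The birch run gives a ladder of rates, read as means between readings. The opening 4.0 min of the birch run gives 0.600 mM min⁻¹. Its last 20.0 min give 0.180 mM min⁻¹, less than the opening, yet at 90 min the readings show 132 mM of J not turned into X. Between 12 min and 23 min the birch run reads 2.77 mM min⁻¹, faster than both of these. The ash run, with the same J and twice the Z, reaches 157.0 mM, which is more than the 117.8 mM of the birch run.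

We therefore reckon with the depth, minus the logarithm of the fraction of J left at 90 min, which is the exponent a pseudo-first-order loss of J would show. The birch run reads 0.637. The elm run reads less, 0.518. Multiplying depth by the square root of the ratio of J to Z gives the stall number, 2.01 from birch and 2.02 from elm. The ash run reads 2.21, so we use the number at 25.0 mM of Z and at 90 min. For cedar it gives a depth of 0.408, and so our own share of 33.5%.

The forecast gives 0.45 for Z, 0.4 for J and 33% for cedar, and it reads the stop in its own words: “so this is catalyst death rather than equilibrium”.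

The cedar run gives 33.0% of its J as X at 90 min. Round the charge of the birch run the orders are 0.39 in J and 0.59 in Z, and the forecast parts from the flask on the order in Z.

    Lx + J ⇌ ZJ (1.572 L mol⁻¹ min⁻¹, 0.2130 min⁻¹)
    ZJ → X + Lx (0.3648 min⁻¹)
    Lx + X → Rx + X (0.5688 L mol⁻¹ min⁻¹)
    Z → Lx (0.1470 min⁻¹)

At the same amount of X, the ash run's rate is 2.6 mM min⁻¹ against 1.8 mM min⁻¹ for the birch run, a ratio of 1.5. Cedar's share is a depth of 0.401, a stall number of 1.98 beside the 2.01 from birch. Put on the alder run, 2.01 gives a share of 56.1% at 90 min, and the reading is 56.2%.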